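**Retrosynthetic overview**
1. Target 10 ⇐ 7-O-prenyl ether 7: the C8 1,1-dimethylallyl group is relayed from the O7–prenyl bond by a C8-directed aromatic [3,3] shift under transient O-silylation.
2. 7 ⇐ 2'-hydroxygenistein 5 + prenyl bromide 6: the aryl–O–prenyl bond is made selectively at the most acidic (7-) hydroxyl.
3. 5 ⇐ 2',4'-di-O-methyl isoflavone 4 by O-demethylation, before any acid-sensitive allyl group is present.
4. 4 ⇐ phloroglucinol 1 + 2,4-dimethoxyphenylacetic acid 2 + one carbon from DMF: C-acylation, then pyranone closure through the O1–C2 bond.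
5. Ring order: rings A and B are bought; the γ-pyrone ring C is the only ring formed (step 1).

Assumption: the target SMILES has no stereocentre and the molecule is achiral, so there is no enantiomer to control; the selectivity issue is regiochemical (C8 versus C6).

**Step 1**
Reactants: 1 phloroglucinol; 2 2,4-dimethoxyphenylacetic acid
Product: 4 3-(2,4-dimethoxyphenyl)-5,7-dihydroxy-4H-chromen-4-one, via deoxybenzoin 3 (not isolated)
Conditions: BF3·Et2O (solvent), 85 °C, 1.5 h; then DMF, MsCl, 70 °C, 2 h; then ice/H2O
Reagents that add atoms: N,N-dimethylformamide, CN(C)C=O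
Why: BF3-mediated Friedel–Crafts C-acylation of phloroglucinol gives deoxybenzoin 3 as its BF2 chelate, whose active methylene is aminomethylenated by the DMF/MsCl Vilsmeier-type reagent and closed by oxa-cyclisation (O1–C2 bond, loss of Me2NH) to the γ-pyrone (one-pot deoxybenzoin route to isoflavones); the B-ring methyl ethers prevent benzofuran formation by a free 2'-OH, and no stereocentre is formed.

**Step 2**
Reactants: 4 3-(2,4-dimethoxyphenyl)-5,7-dihydroxy-4H-chromen-4-one
Product: 5 3-(2,4-dihydroxyphenyl)-5,7-dihydroxy-4H-chromen-4-one (2'-hydroxygenistein)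
Conditions: BBr3 (6 equiv), CH2Cl2, −78 °C → rt, 16 h; then H2O
Reagents that add atoms: none
Why: BBr3 cleavage of aryl methyl ethers (O–B coordination, then bromide SN2 at methyl) is tolerated by the chromone and the free phenols, and at this stage there is no prenyl or allyl group to be damaged by acid.

**Step 3**
Reactants: 5 2'-hydroxygenistein; 6 prenyl bromide (1-bromo-3-methylbut-2-ene)
Product: 7 3-(2,4-dihydroxyphenyl)-5-hydroxy-7-[(3-methylbut-2-en-1-yl)oxy]-4H-chromen-4-one
Conditions: 6 (1.05 equiv), K2CO3 (1.0 equiv), DMF, 0 °C → rt, 12 h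
Reagents that add atoms: none
Why: Williamson O-alkylation; the 7-OH is a vinylogous acid para to C4=O (pKa about 7, against about 9.5–10 for the B-ring hydroxyls and an inert chelated 5-OH), so one equivalent of carbonate gives mainly the 7-phenoxide, which attacks prenyl bromide by SN2 to form the aryl–O–prenyl bond.

**Step 4**
Reactants: 7 3-(2,4-dihydroxyphenyl)-5-hydroxy-7-[(3-methylbut-2-en-1-yl)oxy]-4H-chromen-4-one
Product: 10 3-(2,4-dihydroxyphenyl)-5,7-dihydroxy-8-(2-methylbut-3-en-2-yl)-4H-chromen-4-one (target), via tris-TMS ether 8 (not isolated), via tetrakis-TMS ether 9 (not isolated)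
Conditions: BSA (6 equiv), PhNEt2, 80 °C, 1 h; then 185 °C (sealed tube, Ar), 3 h; then MeOH, K2CO3 (cat.), rt
Reagents that add atoms: none
Why: Proposed new method: a chelation-switched, silyl-gated aromatic Claisen rearrangement in which exhaustive in situ O-silylation replaces the 5-OH···O=C4 hydrogen-bond chelate (which fixes a C6=C7 bond and by resorcinol-ketone bond fixation should steer a 7-O-allyl shift toward C6) by a bulky non-chelated 5-OSiMe3, so the [3,3] shift of the prenyl ether follows the chromone-type C7=C8 bond fixation to the unhindered C8 and delivers the 1,1-dimethylallyl group with allylic inversion, while the released 7-OH is silylated at once and cannot undergo Cope migration or dihydrofuran closure, and methanolysis then removes all silyl groups; the closest known reaction type is the thermal aromatic Claisen rearrangement of 7-prenyloxy-coumarins and -chromones run with an in situ acyl trap; no stereocentre is formed.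

**Compound list**
1 | phloroglucinol (benzene-1,3,5-triol) | Oc1cc(O)cc(O)c1 | starting material
2 | 2,4-dimethoxyphenylacetic acid | COc1ccc(CC(=O)O)c(OC)c1 | starting material
3 | 2-(2,4-dimethoxyphenyl)-1-(2,4,6-trihydroxyphenyl)ethan-1-one (deoxybenzoin) | COc1ccc(CC(=O)c2c(O)cc(O)cc2O)c(OC)c1 | intermediate
4 | 3-(2,4-dimethoxyphenyl)-5,7-dihydroxy-4H-chromen-4-one | COc1ccc(-c2coc3cc(O)cc(O)c3c2=O)c(OC)c1 | intermediate
5 | 3-(2,4-dihydroxyphenyl)-5,7-dihydroxy-4H-chromen-4-one (2'-hydroxygenistein) | O=c1c(-c2ccc(O)cc2O)coc2cc(O)cc(O)c12 | intermediate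
6 | prenyl bromide (1-bromo-3-methylbut-2-ene) | CC(C)=CCBr | starting material
7 | 3-(2,4-dihydroxyphenyl)-5-hydroxy-7-[(3-methylbut-2-en-1-yl)oxy]-4H-chromen-4-one | CC(C)=CCOc1cc(O)c2c(=O)c(-c3ccc(O)cc3O)coc2c1 | intermediate
8 | 3-[2,4-bis(trimethylsilyloxy)phenyl]-7-[(3-methylbut-2-en-1-yl)oxy]-5-(trimethylsilyloxy)-4H-chromen-4-one | CC(C)=CCOc1cc(O[Si](C)(C)C)c2c(=O)c(-c3ccc(O[Si](C)(C)C)cc3O[Si](C)(C)C)coc2c1 | intermediate
9 | 3-[2,4-bis(trimethylsilyloxy)phenyl]-8-(2-methylbut-3-en-2-yl)-5,7-bis(trimethylsilyloxy)-4H-chromen-4-one | C=CC(C)(C)c1c(O[Si](C)(C)C)cc(O[Si](C)(C)C)c2c(=O)c(-c3ccc(O[Si](C)(C)C)cc3O[Si](C)(C)C)coc12 | intermediate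
10 | 3-(2,4-dihydroxyphenyl)-5,7-dihydroxy-8-(2-methylbut-3-en-2-yl)-4H-chromen-4-one (achiral) | C=CC(C)(C)c1c(O)cc(O)c2c(=O)c(-c3ccc(O)cc3O)coc12 | target

**Step count and risks**
Total step count: 4. Longest linear sequence: 4 steps (1 + 2 → 4 → 5 → 7 → 10).

The three steps most likely to fail:

Step 4 (the proposed new step). The risks are incomplete 5-O-silylation, which would leak product to C6, and thermal loss of isoprene from the prenyl ether. The fallback uses known chemistry with discrete ester protection; it sets out from 7 and comes back at 10. Acetylation of 7 (Ac2O, pyridine, cat. DMAP, rt) gives 5,2',4'-tri-O-acetyl-7-O-prenyl-2'-hydroxygenistein F1. The 5-O-acyl group removes the chelate in the same way as the silyl group. A thermal Claisen rearrangement of F1 in N,N-diethylaniline with acetic anhydride as phenol trap (185 °C) gives 8-(1,1-dimethylallyl)-2'-hydroxygenistein tetraacetate F2. Methanolysis (K2CO3, MeOH, rt) then gives 10.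

Step 3 (site-selective O-prenylation). The risks are 4'-O or 2'-O over-alkylation and C-alkylation of the phloroglucinol-type ring. The fallback changes from phenoxide alkylation to a redox condensation that activates the alcohol instead; it sets out from 5 and comes back at 7. A Mitsunobu etherification of 5 with 3-methylbut-2-en-1-ol (PPh3, DIAD, THF, 0 °C → rt, 1.05 equiv each) engages the most acidic 7-OH first and involves no free phenoxide, which suppresses C-alkylation. It makes no new compound.

Step 1 (one-pot acylation and annulation). The risks are incomplete acylation or a poor ring closure with the ortho-methoxylated benzyl ketone. The fallback is a stepwise nitrile route with isolation of the ketone; it sets out from 1 and comes back at 4. Houben–Hoesch condensation of 1 with commercial 2,4-dimethoxyphenylacetonitrile (ZnCl2, HCl gas, Et2O, 0 °C) gives 2-(2,4-dimethoxyphenyl)-1-(2,4,6-trihydroxyphenyl)ethan-1-iminium chloride F3. Hydrolysis in boiling water gives deoxybenzoin 3, now isolated and purified. Ring closure with triethyl orthoformate (pyridine, cat. piperidine, reflux) gives 4.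

**Further compounds**
F1 | step 4 | 5,2',4'-tri-O-acetyl-7-O-prenyl-2'-hydroxygenistein | CC(C)=CCOc1cc(OC(C)=O)c2c(=O)c(-c3ccc(OC(C)=O)cc3OC(C)=O)coc2c1
F2 | step 4 | 8-(1,1-dimethylallyl)-2'-hydroxygenistein tetraacetate | C=CC(C)(C)c1c(OC(C)=O)cc(OC(C)=O)c2c(=O)c(-c3ccc(OC(C)=O)cc3OC(C)=O)coc12
F0 | step 3 | none | none
F3 | step 1 | 2-(2,4-dimethoxyphenyl)-1-(2,4,6-trihydroxyphenyl)ethan-1-iminium chloride | COc1ccc(CC(=[NH2+])c2c(O)cc(O)cc2O)c(OC)c1.[Cl-]
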